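The cyclohexenone ring (C1 carbonyl, C2=C3 alkene, C4, stereocentre C5, C6) is closed at C5–C6, the bond from the ketone α-carbon to the allylic stereocentre. Because C6 ends as CH2 and C3 as an sp2 CH, a carboxyl on C6 and an oxygen on C3 can be tied into a temporary β-keto-δ-lactone that carries an (R)-propargylic alcohol. One Mitsunobu operation alkylates C6 with inversion at C5 to a 2-oxabicyclo[2.2.2]octanedione, which unravels in the same flask by β-elimination and decarboxylation to (R)-5-ethynylcyclohex-2-enone. Ruthenium-catalysed alkene–alkyne coupling, Morita–Baylis–Hillman hydroxymethylation and double acylation complete the target.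

Key step: step 5

Remark on the chemistry: (R)-BINOL is assumed to give the (5R)-aldol from the ynal as it does from aryl aldehydes (alkynyl and aryl rank alike); if the sense is opposite, (S)-BINOL is used; 2 is used as the commercial reagent without defined ketene-acetal geometry.

Step 1
Reactants: 1 3-(trimethylsilyl)prop-2-ynal; 2 1-methoxy-1,3-bis(trimethylsilyloxy)buta-1,3-diene
Product: 3 methyl (5R)-5-hydroxy-3-oxo-7-(trimethylsilyl)hept-6-ynoate
Conditions: Ti(OiPr)4 (10 mol%), (R)-BINOL (10 mol%), 4 Å MS, THF, −78 °C → rt; then TFA, −78 °C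
Reagents that add atoms: none
Why: Catalytic enantioselective vinylogous Mukaiyama aldol: the chiral titanium BINOLate activates the unhindered ynal and shields one face, so the dienolate terminus should add to set the (R)-carbinol (the future C5), and TFA cleaves the silyl groups to the β-keto ester.

Step 2
Reactants: 3 methyl (5R)-5-hydroxy-3-oxo-7-(trimethylsilyl)hept-6-ynoate
Product: 4 methyl (3S,5R)-3,5-dihydroxy-7-(trimethylsilyl)hept-6-ynoate
Conditions: Et2BOMe, NaBH4, THF/MeOH 4:1, −78 °C; AcOH, then MeOH co-evaporation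
Reagents that add atoms: none
Why: Narasaka–Prasad reduction: the diethylboron chelate of the β-hydroxy ketone should take hydride on the axial face to give the 1,3-syn diol, which fixes the temporary (3S) centre (the future C3, erased later).

Step 3
Reactants: 4 methyl (3S,5R)-3,5-dihydroxy-7-(trimethylsilyl)hept-6-ynoate
Product: 5 methyl (5S,7R)-5,7-dihydroxy-3-oxo-9-(trimethylsilyl)non-8-ynoate
Conditions: MeOAc (6 equiv), LiN(iPr)2 (6 equiv), THF, −78 °C; add 4, −78 → −30 °C; 1 M HCl
Reagents that add atoms: methyl acetate, CC(=O)OC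
Why: Crossed Claisen condensation: excess lithium enolate of methyl acetate should acylate at the ester of the dialkoxide, and the product is protected from over-addition as its β-keto ester enolate; no stereocentre is touched.

Step 4
Reactants: 5 methyl (5S,7R)-5,7-dihydroxy-3-oxo-9-(trimethylsilyl)non-8-ynoate
Product: 6 (6S)-6-[(2R)-2-hydroxybut-3-yn-1-yl]oxane-2,4-dione
Conditions: K2CO3 (3 equiv), MeOH, rt; then 1 M HCl to pH 2
Reagents that add atoms: none
Why: Base-mediated lactonization (intramolecular transesterification): the 5-hydroxyl should close the six-membered β-keto-δ-lactone rather than the eight-membered ring through the 7-hydroxyl, and methanolic carbonate removes the alkynyl silyl group in the same pot, with both stereocentres retained.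

Step 5
Reactants: 6 (6S)-6-[(2R)-2-hydroxybut-3-yn-1-yl]oxane-2,4-dione
Product: 9 (5R)-5-ethynylcyclohex-2-en-1-one, via bicyclic keto lactone 7 (not isolated), via keto acid 8 (not isolated)
Conditions: PPh3 (1.3 equiv), DIAD (1.3 equiv), THF (0.02 M), 0 °C → rt; then DBU (0.2 equiv), 50 °C
Reagents that add atoms: none
Why: The betaine from PPh3 and DIAD is protonated by the dione (pKa about 5) and turns the propargylic hydroxyl into an oxyphosphonium group, which the enolate carbon between the two carbonyls displaces by SN2; the closest known reaction type is the Mitsunobu C-alkylation of active-methylene compounds by secondary alcohols. The C5–C6 bond closes the carbocycle in a 6-(enolendo)-exo-tet mode through a boat-shaped lactone and gives the 2-oxabicyclo[2.2.2]octane 7. The configuration at C5 is controlled by inversion of the (R)-carbinol (the descriptor stays R because the CIP ranking changes), and the bridgehead centre at C6 is dictated by the lactone anchor and disappears later. The step needs C- over O-alkylation of the ambident dione, which the tether should secure because O-alkylation through either oxygen would put a bridgehead enol ether into a bicyclo[3.3.1] frame. DBU then enolizes the ketone at C2, its only non-bridgehead α-carbon, and expels the bridgehead carboxylate by E1cB retro-oxa-Michael opening, which places the double bond at C2=C3 and nowhere else. The β-keto acid 8 so formed should lose CO2 on warming, so C6 ends as CH2 and the activating group leaves no trace.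

Step 6
Reactants: 10 [(2S)-2-methyloxiran-2-yl]methanol
Product: 11 (2R)-2-methylpent-4-ene-1,2-diol
Conditions: CH2=CHMgBr (3 equiv), CuI (10 mol%), THF, −30 → 0 °C; aq. NH4Cl
Reagents that add atoms: vinylmagnesium bromide, C=C[Mg]Br
Why: Copper-catalysed epoxide opening by the vinyl Grignard at the unsubstituted epoxide carbon; the quaternary centre is not a reacting centre and is retained (S becomes R only through the change in CIP ranking).

Step 7
Reactants: 9 (5R)-5-ethynylcyclohex-2-en-1-one; 11 (2R)-2-methylpent-4-ene-1,2-diol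
Product: 12 (5R)-5-[(4E,6R)-6,7-dihydroxy-6-methylhepta-1,4-dien-2-yl]cyclohex-2-en-1-one
Conditions: [CpRu(MeCN)3]PF6 (10 mol%), acetone, rt
Reagents that add atoms: none
Why: Ruthenium-catalysed alkene–alkyne coupling (formal Alder-ene reaction): oxidative cyclization on the cationic CpRu fragment should join the internal alkyne carbon to the terminal alkene carbon, β-hydride elimination of an allylic hydrogen gives the (E)-alkene and reductive elimination the 1,1-disubstituted alkene, with neither stereocentre involved.

Step 8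
Reactants: 12 (5R)-5-[(4E,6R)-6,7-dihydroxy-6-methylhepta-1,4-dien-2-yl]cyclohex-2-en-1-one
Product: 13 (5R)-5-[(4E,6R)-6,7-dihydroxy-6-methylhepta-1,4-dien-2-yl]-2-(hydroxymethyl)cyclohex-2-en-1-one
Conditions: 37% aq. CH2O, DMAP (0.2 equiv), THF/H2O, rt
Reagents that add atoms: formaldehyde, C=O
Why: Morita–Baylis–Hillman reaction: DMAP adds reversibly at C3, the enolate captures formaldehyde at C2 and loss of DMAP returns the enone, leaving the remote stereocentres untouched.

Step 9
Reactants: 13 (5R)-5-[(4E,6R)-6,7-dihydroxy-6-methylhepta-1,4-dien-2-yl]-2-(hydroxymethyl)cyclohex-2-en-1-one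
Product: 14 [(2R,3E)-2-hydroxy-2-methyl-6-[(1R)-4-[(2-methylpropanoyloxy)methyl]-5-oxocyclohex-3-en-1-yl]hepta-3,6-dien-1-yl] 2-methylpropanoate
Conditions: i-PrCOCl (2.3 equiv), pyridine, CH2Cl2, −10 → 0 °C
Reagents that add atoms: 2-methylpropanoyl chloride, CC(C)C(Cl)=O
Why: Acylation of alcohols by an acid chloride: the two primary hydroxyls should react, while the tertiary allylic alcohol is too hindered under these conditions.

Compound list
1 | 3-(trimethylsilyl)prop-2-ynal | C[Si](C)(C)C#CC=O | starting material
2 | 1-methoxy-1,3-bis(trimethylsilyloxy)buta-1,3-diene | COC(O[Si](C)(C)C)=CC(=C)O[Si](C)(C)C | starting material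
3 | methyl (5R)-5-hydroxy-3-oxo-7-(trimethylsilyl)hept-6-ynoate | COC(=O)CC(=O)C[C@@H](O)C#C[Si](C)(C)C | intermediate
4 | methyl (3S,5R)-3,5-dihydroxy-7-(trimethylsilyl)hept-6-ynoate | COC(=O)C[C@@H](O)C[C@@H](O)C#C[Si](C)(C)C | intermediate
5 | methyl (5S,7R)-5,7-dihydroxy-3-oxo-9-(trimethylsilyl)non-8-ynoate | COC(=O)CC(=O)C[C@@H](O)C[C@@H](O)C#C[Si](C)(C)C | intermediate
6 | (6S)-6-[(2R)-2-hydroxybut-3-yn-1-yl]oxane-2,4-dione | O=C1CC(=O)C[C@H](C[C@@H](O)C#C)O1 | intermediate
7 | (1S,4R,8R)-8-ethynyl-2-oxabicyclo[2.2.2]octane-3,5-dione | O=C1O[C@@H]2CC(=O)[C@H]1[C@H](C#C)C2 | intermediate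
8 | (1R,6R)-6-ethynyl-2-oxocyclohex-3-ene-1-carboxylic acid | OC(=O)[C@H]1C(=O)C=CC[C@H]1C#C | intermediate
9 | (5R)-5-ethynylcyclohex-2-en-1-one | O=C1C=CC[C@@H](C#C)C1 | intermediate
10 | [(2S)-2-methyloxiran-2-yl]methanol | OC[C@@]1(C)CO1 | starting material
11 | (2R)-2-methylpent-4-ene-1,2-diol | C=CC[C@@](C)(O)CO | intermediate
12 | (5R)-5-[(4E,6R)-6,7-dihydroxy-6-methylhepta-1,4-dien-2-yl]cyclohex-2-en-1-one | C=C(C/C=C/[C@@](C)(O)CO)[C@@H]1CC=CC(=O)C1 | intermediate
13 | (5R)-5-[(4E,6R)-6,7-dihydroxy-6-methylhepta-1,4-dien-2-yl]-2-(hydroxymethyl)cyclohex-2-en-1-one | C=C(C/C=C/[C@@](C)(O)CO)[C@@H]1CC=C(CO)C(=O)C1 | intermediate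
14 | [(2R,3E)-2-hydroxy-2-methyl-6-[(1R)-4-[(2-methylpropanoyloxy)methyl]-5-oxocyclohex-3-en-1-yl]hepta-3,6-dien-1-yl] 2-methylpropanoate | C=C(C/C=C/[C@@](C)(O)COC(=O)C(C)C)[C@@H]1CC=C(COC(=O)C(C)C)C(=O)C1 | target

Total step count: 9. Longest linear sequence: 8 (steps 1–5 and 7–9; step 6 makes the side-chain fragment).

Steps most likely to fail

Step 5. The ambident dione may be alkylated at oxygen, or the activated carbinol may eliminate to an enyne before the strained bicycle closes. The fallback replaces the redox condensation by a discrete sulfonate and a lithium enolate. It sets out from 6: MsCl (2.2 equiv) and Et3N in CH2Cl2 at −20 °C should give the bis-mesylate (2R)-1-[(2S)-4-(methanesulfonyloxy)-6-oxo-3,6-dihydro-2H-pyran-2-yl]but-3-yn-2-yl methanesulfonate F1. LiOH in THF/H2O at 0 °C then cleaves the enol sulfonate, and the lithium-chelated enolate, whose oxygens are tied up by the cation, should displace the propargylic mesylate at carbon with inversion. This comes back to the route at 7, which is taken on to 9 by the DBU treatment of step 5.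

Step 7. Bond formation may leak to the terminal alkyne carbon (linear 1,4-diene) because the alkyne is α-branched, or the diol may sequester the ruthenium. The fallback builds the side chain stepwise and sets out from 9. Markovnikov hydrosilylation (HSiEt3, [Cp*Ru(MeCN)3]PF6 cat., CH2Cl2) should give (5R)-5-[1-(triethylsilyl)ethenyl]cyclohex-2-en-1-one F2. Iododesilylation (N-iodosuccinimide, HFIP, 0 °C) should give (5R)-5-(1-iodoethenyl)cyclohex-2-en-1-one F3. Stille coupling with allyltributylstannane (Pd(PPh3)4, CuI, DMF) should give (5R)-5-(penta-1,4-dien-2-yl)cyclohex-2-en-1-one F4. Its monosubstituted alkene is then joined by cross-metathesis (second-generation Hoveyda–Grubbs catalyst, CH2Cl2, 40 °C) to (2R)-2-methylbut-3-ene-1,2-diol F5. F5 is made from racemic 2-methyl-2-vinyloxirane by palladium-catalysed dynamic kinetic asymmetric hydration (Pd2(dba)3, chiral N,N'-bis(2-diphenylphosphinobenzoyl)cyclohexane-1,2-diamine ligand, NaHCO3, BEt3, CH2Cl2/H2O). The sequence comes back to the route at 12.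

Step 3. The polyanionic dialkoxide may aggregate and stall the acylation, or the β-alkoxide ester may fragment by retro-aldol on warming. The fallback does the two-carbon extension on a protected acid under neutral conditions and sets out from 4. 2,2-Dimethoxypropane with PPTS should give methyl 2-[(4S,6R)-2,2-dimethyl-6-[(trimethylsilyl)ethynyl]-1,3-dioxan-4-yl]acetate F6. LiOH (THF/H2O) hydrolyses the ester and removes the silyl group to give 2-[(4S,6R)-6-ethynyl-2,2-dimethyl-1,3-dioxan-4-yl]acetic acid F7. Activation with carbonyldiimidazole and decarboxylative C-acylation of potassium 3-methoxy-3-oxopropanoate (MgCl2, Et3N, THF) should give methyl 4-[(4S,6R)-6-ethynyl-2,2-dimethyl-1,3-dioxan-4-yl]-3-oxobutanoate F8. Aqueous HCl in MeOH removes the acetonide to give methyl (5S,7R)-5,7-dihydroxy-3-oxonon-8-ynoate F9. K2CO3/MeOH as in step 4 then comes back to the route at 6.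

Further compounds
F1 | step 5 | (2R)-1-[(2S)-4-(methanesulfonyloxy)-6-oxo-3,6-dihydro-2H-pyran-2-yl]but-3-yn-2-yl methanesulfonate | O=C1C=C(OS(C)(=O)=O)C[C@H](C[C@@H](OS(C)(=O)=O)C#C)O1
F2 | step 7 | (5R)-5-[1-(triethylsilyl)ethenyl]cyclohex-2-en-1-one | CC[Si](CC)(CC)C(=C)[C@@H]1CC=CC(=O)C1
F3 | step 7 | (5R)-5-(1-iodoethenyl)cyclohex-2-en-1-one | C=C(I)[C@@H]1CC=CC(=O)C1
F4 | step 7 | (5R)-5-(penta-1,4-dien-2-yl)cyclohex-2-en-1-one | C=CCC(=C)[C@@H]1CC=CC(=O)C1
F5 | step 7 | (2R)-2-methylbut-3-ene-1,2-diol | C=C[C@@](C)(O)CO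
F6 | step 3 | methyl 2-[(4S,6R)-2,2-dimethyl-6-[(trimethylsilyl)ethynyl]-1,3-dioxan-4-yl]acetate | COC(=O)C[C@@H]1C[C@H](C#C[Si](C)(C)C)OC(C)(C)O1
F7 | step 3 | 2-[(4S,6R)-6-ethynyl-2,2-dimethyl-1,3-dioxan-4-yl]acetic acid | OC(=O)C[C@@H]1C[C@H](C#C)OC(C)(C)O1
F8 | step 3 | methyl 4-[(4S,6R)-6-ethynyl-2,2-dimethyl-1,3-dioxan-4-yl]-3-oxobutanoate | COC(=O)CC(=O)C[C@@H]1C[C@H](C#C)OC(C)(C)O1
F9 | step 3 | methyl (5S,7R)-5,7-dihydroxy-3-oxonon-8-ynoate | COC(=O)CC(=O)C[C@@H](O)C[C@@H](O)C#C
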